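**Retrosynthetic overview**
- The C10'–O bond is cut last. An enantioselective Markovnikov hydroacetoxylation of a terminal alkene installs the acetate and the only stereocentre in one operation.
- The C6–C1' bond is cut next. Undec-10-enyllithium replaces one methoxy group of the symmetrical 2,6-dimethoxy-3,5-dimethyl-4-pyranone by addition–elimination.
- The pyranone is the only ring and is formed first. It closes through its O1–C bond by cyclodehydration of dimethyl 2,4-dimethyl-3-oxopentanedioate.
- That diester comes from double C-methylation of dimethyl 3-oxopentanedioate.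

**Assumption:** the route is written for the enantiomer of the cobalt catalyst that gives the (S)-acetate. The sense of induction of the new reaction is checked on the first run by chiral HPLC against material from the known-chemistry fallback, and the result fixes which of the two equally cheap catalyst enantiomers is used.

**Step 1**
Reactants: 1 dimethyl 3-oxopentanedioate
Product: 2 dimethyl 2,4-dimethyl-3-oxopentanedioate (mixture of diastereomers)
Conditions: MeI (2.1 equiv), K2CO3 (2.2 equiv), acetone, reflux, 16 h
Reagents that add atoms: iodomethane, CI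
Why: This is a double enolate C-alkylation of a 1,3-dicarbonyl compound in which, after the first methylation, the unsubstituted CH2 on the other side is more acidic and less hindered and takes the second methyl group; both new stereocentres become sp2 in step 2 and do not matter.

**Step 2**
Reactants: 2 dimethyl 2,4-dimethyl-3-oxopentanedioate
Product: 3 2,6-dimethoxy-3,5-dimethyl-4H-pyran-4-one
Conditions: 20% oleum (SO3 in H2SO4), 0 °C to rt; poured on ice, CH2Cl2 extraction
Reagents that add atoms: none
Why: This is an acid-mediated cyclodehydration (C–O ring closure) in which the oxygen of one enolised ester attacks the other, acid-activated ester carbon, with SO3 taking up the water and the conjugated pyranone providing the driving force while both methoxy groups stay in place.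

**Step 3**
Reactants: 3 2,6-dimethoxy-3,5-dimethyl-4H-pyran-4-one; 4 11-bromoundec-1-ene
Product: 7 2-methoxy-3,5-dimethyl-6-(undec-10-en-1-yl)-4H-pyran-4-one, via undec-10-en-1-yllithium 5 (not isolated), via lithium dienolate adduct 6 (not isolated)
Conditions: 4, t-BuLi (2.0 equiv), Et2O/pentane, −78 °C, 30 min; then 3 (1.2 equiv) in THF, −78 to −20 °C; H2O quench
Reagents that add atoms: none
Why: Lithium–bromine exchange gives the primary alkyllithium, which attacks the ester-like C6 of the vinylogous carbonate rather than the donor-deactivated, methyl-flanked C4 carbonyl (conjugate addition–elimination, a vinylogous acyl substitution), and adduct 6 keeps its methoxide at −78 °C, which protects the second methoxy group until the organolithium is consumed.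

**Step 4**
Reactants: 7 2-methoxy-3,5-dimethyl-6-(undec-10-en-1-yl)-4H-pyran-4-one
Product: 8 (2S)-11-(6-methoxy-3,5-dimethyl-4-oxo-4H-pyran-2-yl)undecan-2-yl acetate
Conditions: Co(C36H52N2O2) [trans-N,N'-bis(3,5-di-tert-butylsalicylidene)cyclohexane-1,2-diaminato complex of divalent cobalt] (5 mol %, one enantiomer, selected for the (S)-acetate), PhI(OAc)2 (1.3 equiv), PhSiH3 (1.2 equiv, slow addition), CH2Cl2, −20 °C, N2, dark
Reagents that add atoms: (diacetoxyiodo)benzene, CC(=O)OI(OC(C)=O)c1ccccc1
Why: Proposed new method: enantioselective intermolecular Markovnikov hydroacetoxylation of an unactivated 1-alkene by metal-hydride hydrogen atom transfer and radical–polar crossover, in which the trivalent-iodine oxidant converts the divalent cobalt salen into a trivalent cobalt acetate, PhSiH3 turns this into a trivalent cobalt hydride that gives an H atom to the terminal CH2 of 7 (the tetrasubstituted pyranone C=C bonds do not react), the secondary C10' radical is caught reversibly by the chiral divalent cobalt, one-electron oxidation gives a tetravalent sec-alkylcobalt, and acetate delivered by a second chiral cobalt acetate unit displaces cobalt with inversion, so that the two rapidly interconverting diastereomeric alkylcobalt species are funnelled (Curtin–Hammett) through the faster one to the (S)-C–O bond; the closest known reaction types are the racemic cobalt-salen/silane/oxidant hydroacyloxylation of unactivated alkenes and the enantioselective intramolecular cobalt-salen hydroalkoxylation that gives 2-methyltetrahydrofurans, which shows that such a catalyst can tell CH3 from CH2R at this type of carbon.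

**Compound list**
1 | dimethyl 3-oxopentanedioate (dimethyl 1,3-acetonedicarboxylate) | COC(=O)CC(=O)CC(=O)OC | starting material
2 | dimethyl 2,4-dimethyl-3-oxopentanedioate (mixture of diastereomers) | COC(=O)C(C)C(=O)C(C)C(=O)OC | intermediate
3 | 2,6-dimethoxy-3,5-dimethyl-4H-pyran-4-one | COc1oc(OC)c(C)c(=O)c1C | intermediate
4 | 11-bromoundec-1-ene | C=CCCCCCCCCCBr | starting material
5 | undec-10-en-1-yllithium | [Li]CCCCCCCCCC=C | intermediate
6 | lithium 2,6-dimethoxy-3,5-dimethyl-2-(undec-10-en-1-yl)-2H-pyran-4-olate (racemic) | COC1=C(C)C(O[Li])=C(C)C(OC)(CCCCCCCCCC=C)O1 | intermediate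
7 | 2-methoxy-3,5-dimethyl-6-(undec-10-en-1-yl)-4H-pyran-4-one | COc1oc(CCCCCCCCCC=C)c(C)c(=O)c1C | intermediate
8 | (2S)-11-(6-methoxy-3,5-dimethyl-4-oxo-4H-pyran-2-yl)undecan-2-yl acetate | COc1oc(CCCCCCCCC[C@H](C)OC(C)=O)c(C)c(=O)c1C | target

**Total step count:** 4. **Longest linear sequence:** 4 (1 → 2 → 3 → 7 → 8).

**Steps most likely to fail**

**Step 4 (the proposed new reaction).**
- Risks: the ee may be too low, because the catalyst must tell methyl from a linear chain without a tethered nucleophile. Alkene isomerisation and simple reduction of the alkene are also possible.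
- The fallback uses known chemistry, sets out from 7 and comes back at 8. The stereocentre is then set by C–H rather than C–O bond formation.
- Tsuji–Wacker oxidation of 7 (PdCl2 10 mol %, CuCl 1 equiv, O2, DMF/H2O, rt) gives the methyl ketone 2-methoxy-3,5-dimethyl-6-(10-oxoundecyl)-4H-pyran-4-one F1.
- Prelog-selective enzymatic reduction gives 6-[(10S)-10-hydroxyundecyl]-2-methoxy-3,5-dimethyl-4H-pyran-4-one F2. It uses the alcohol dehydrogenase ADH-A of Rhodococcus ruber, catalytic NADH, i-PrOH and phosphate buffer pH 7.5 at 30 °C.
- Acetylation (Ac2O, DMAP, pyridine, 0 °C) gives 8 with retention of configuration.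

**Step 3.**
- Risks: attack at the C4 carbonyl, a second substitution, or an unclean lithium–bromine exchange.
- The fallback sets out from 4 (with 3) and comes back at 7. It uses a soft, stabilised carbanion and removes the activating group afterwards.
- Heating 4 with PhSO2Na in DMF at 80 °C gives undec-10-en-1-yl phenyl sulfone F3.
- n-BuLi in THF at −78 °C gives [1-(phenylsulfonyl)undec-10-en-1-yl]lithium F4.
- Two equivalents of F4 react with 3 by addition–elimination to give racemic 2-methoxy-3,5-dimethyl-6-[1-(phenylsulfonyl)undec-10-en-1-yl]-4H-pyran-4-one F5. Its acidic C1'–H is deprotonated in the flask, which blocks a second substitution.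
- Reductive desulfonylation of this vinylogous β-keto sulfone (SmI2, THF/MeOH, −78 °C) gives 7.

**Step 2.**
- Risks: O-demethylation, sulfonation or a low yield in oleum.
- The fallback sets out from 4 and comes back at 7. It builds the ring on an acyclic chain that already carries the side chain, so 2 and 3 are not needed.
- Mg in THF converts 4 into undec-10-en-1-ylmagnesium bromide F6. CO2 followed by aqueous HCl gives dodec-11-enoic acid F7.
- CDI in THF gives 1-(1H-imidazol-1-yl)dodec-11-en-1-one F8.
- Commercial methyl 2-methyl-3-oxopentanoate with LDA (2.2 equiv, THF, −78 to 0 °C) gives its dilithium dienediolate F9.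
- F9 is acylated at the γ-carbon by F8 to give methyl 2,4-dimethyl-3,5-dioxohexadec-15-enoate F10.
- DBU in refluxing toluene closes the ring to 4-hydroxy-3,5-dimethyl-6-(undec-10-en-1-yl)-2H-pyran-2-one F11.
- MeOTf in CH2Cl2, followed by aqueous NaHCO3, methylates the C2 carbonyl oxygen and gives 7.

**Further compounds**
F1 | step 4 | 2-methoxy-3,5-dimethyl-6-(10-oxoundecyl)-4H-pyran-4-one | COc1oc(CCCCCCCCCC(C)=O)c(C)c(=O)c1C
F2 | step 4 | 6-[(10S)-10-hydroxyundecyl]-2-methoxy-3,5-dimethyl-4H-pyran-4-one | COc1oc(CCCCCCCCC[C@H](C)O)c(C)c(=O)c1C
F3 | step 3 | undec-10-en-1-yl phenyl sulfone | C=CCCCCCCCCCS(=O)(=O)c1ccccc1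
F4 | step 3 | [1-(phenylsulfonyl)undec-10-en-1-yl]lithium | [Li]C(CCCCCCCCC=C)S(=O)(=O)c1ccccc1
F5 | step 3 | 2-methoxy-3,5-dimethyl-6-[1-(phenylsulfonyl)undec-10-en-1-yl]-4H-pyran-4-one (racemic) | COc1oc(C(CCCCCCCCC=C)S(=O)(=O)c2ccccc2)c(C)c(=O)c1C
F6 | step 2 | undec-10-en-1-ylmagnesium bromide | Br[Mg]CCCCCCCCCC=C
F7 | step 2 | dodec-11-enoic acid | C=CCCCCCCCCCC(=O)O
F8 | step 2 | 1-(1H-imidazol-1-yl)dodec-11-en-1-one | C=CCCCCCCCCCC(=O)n1ccnc1
F9 | step 2 | dilithium dienediolate of methyl 2-methyl-3-oxopentanoate | CC=C(O[Li])C(C)=C(O[Li])OC
F10 | step 2 | methyl 2,4-dimethyl-3,5-dioxohexadec-15-enoate (mixture of diastereomers and enol forms) | COC(=O)C(C)C(=O)C(C)C(=O)CCCCCCCCCC=C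
F11 | step 2 | 4-hydroxy-3,5-dimethyl-6-(undec-10-en-1-yl)-2H-pyran-2-one | Cc1c(O)c(C)c(CCCCCCCCCC=C)oc1=O
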